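## Analysis of the target

Ferugin (22) is a daucane sesquiterpenoid ester, a bicyclo[5.3.0]decane in which cyclopentane ring A (C1–C5) and cycloheptane ring B (C1, C5–C10) share the C1–C5 bond. C1 carries a methyl group (C15), C4 an isopropyl group and a tertiary hydroxyl, O6 a 4-hydroxybenzoyl group, C8 an exocyclic methylene (C14) and C9 a secondary allylic hydroxyl. There are five stereocentres, (1R,4R,5S,6S,9S); C4, C5 and C6 are contiguous, C1 is a further neighbour of C5, and C1 and C4 are fully substituted. With the C15 methyl as reference, the C4 hydroxyl lies on the same face, while H5 (trans ring fusion), the C6 acyloxy group and the C9 hydroxyl lie on the opposite face, so O6 and O9 face each other across ring B. Sensitive points are the allylic alcohol with its 1,1-disubstituted alkene (ionisation, transposition), the aryl ester flanked by free hydroxyls (acyl migration, above all to O9), the tertiary alcohol (elimination) and the free phenol. The difficulty lies in the quaternary C1 next to the ring-fusion carbon C5 and the fully substituted C4, in closing a seven-membered ring around them, and in acylating one hydroxyl out of three. The strategy rests on one observation: C4, its isopropyl group, C3, C2, C1, C15, C5 and C6 are the ten carbons of terpinen-4-ol (1), with C4 already in the right configuration. The rest of ring B (C7–C10 with C14) can then be added as one carbon (C7) plus four carbons (C8, C9, C10, C14) across a diene.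

## Retrosynthetic reasoning

**22 to 21.** The two O–Si bonds are cut last. Both silyl ethers fall in one fluoride treatment, and until then the phenol and the tertiary C4 hydroxyl stay masked in every step where they would interfere (carbenoid O–H insertion, acylation). The forward step has to cleave a hindered tertiary silyl ether without moving the aroyl group from O6 to O9.

**21 to 20.** The unit C14=C8–C9(OH) is traced back to an 8,9-epoxide with iodine on C14. No C–C bond is cut here. The gain is that in 20 the C9 oxygen is still tied up in the epoxide, so O6 is the only hydroxyl that can be acylated one step earlier. The forward reaction is a reductive elimination that breaks C14–I and C8–O but not C9–O, so the C9 configuration is carried over unchanged.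

**20 to 15 and 19.** The ester C–O bond between O6 and the aroyl carbon is cut. At the stage of 15 the molecule has a single free hydroxyl, which removes the selectivity problem that a late acylation of a 6,9-diol would bring. 19 comes from 16 through 18, with 17 formed and cleaved in the same flask.

**15 to 14 to 13 to 12.** The C14–I bond goes back to the primary hydroxyl of 14. The two C–O bonds of the epoxide go back to the allylic alcohol 13 by Sharpless epoxidation. The allylic hydroxyl confines the oxidant to C8=C9 and allows reagent control over C9. 13 is the reduction product of ester 12, so C14 is carried as an ester from the key step and never has to be introduced separately.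

**12 to 10.** The C5–H and C6–O bonds are cut together, as a syn hydroboration of C5=C6. This alkene is exactly what the key step leaves behind, and one operation sets two stereocentres and the trans ring fusion under the control of the C15 methyl group. The forward step must discriminate between the hindered, electron-rich C5=C6 bond and the conjugated ester.

**10 to 6 and 8 (through 9).** C7–C8 and C1–C10 are cut. This is the only pair of cuts that leaves ring A and the C4 stereocentre untouched in a simple diene (6) and puts all remaining carbons, C14 included, into one small reagent (8). Forward, a vinylcarbenoid cyclopropanates the vinyl group of 6 and the resulting cis-divinylcyclopropane 9 rearranges. The step must select one alkene of the diene and one face of it.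

**6 to 5 to 4 to 2 to 1, and 8 to 7.** C6=C7 is cut by a Wittig disconnection, which makes C7 the one-carbon unit. The C1=C5 bond of 5 is cut by an aldol condensation disconnection to the keto aldehyde 4. 4 is the ozonolysis product of the silyl ether 2 of 1. In effect the six-membered ring of 1 is opened at its alkene and re-closed one atom smaller, with the carbinol carbon as a spectator. 8 comes from 7 by diazo transfer.

## Alternatives that were turned down

**Alternative 1:** C1–C5 and C7–C8 are disconnected at once, so both rings come from an open chain, the chloromethyl ketone A2. It carries C5–C6–C7 as a latent oxyallyl cation and C1=C10–C9=C8 as a 2-silyloxydiene.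
- Forward key step: ionisation of A2 by base in a fluorinated alcohol and intramolecular (4+3) cycloaddition to the trans-fused bicyclic ketone A1.
- For it: two rings, two C–C bonds and both ring-fusion centres are made in one step, and oxygen is already on C6 and C9 in A1, so no hydroboration is needed. On rings per step and on oxygenation at C6 and C9 it is stronger than the chosen route.
- Against it:
  - A2 is acyclic, so C4 must be made by asymmetric synthesis instead of bought, and the chain needs about twice as many steps as 6.
  - C1 and C5 would both be set relative to C4 by one tether conformation (two diene faces, compact or extended transition state), with no reagent control available.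
  - The silyl dienol ether must survive a protic ionising medium.
  - In A1 the C4 silyloxy group is β to the C6 ketone with the acidic H5 between them, an arrangement prone to E1cB loss.
  - The enol ether of A1 points to C10 although C14 has to enter at C8.
  - Reduction of the C6 ketone would have to deliver hydride from the methyl-bearing face.
- Comparison: the chosen route takes C4 from 1, creates one new carbon stereocentre (C1) under catalyst control, brings C14 in with the carbenoid, and sets C5 and C6 together by one syn addition.

**Alternative 2:** Only C7–C8 is disconnected; ring B is closed last on a finished ring A. The precursor A4 has a silyl enol ether (C6=C7) on C5 and a silyloxy propargyl arm (C10–C9–C8≡C14) on C1.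
- Forward key step: a cationic phosphine–gold catalyst activates the alkyne of A4 and C7 attacks it (7-exo-dig Conia-ene closure) to give A3.
- For it: the exocyclic methylene, the C9 silyl ether and the C6 oxygen appear in A3 exactly where 22 needs them. The endgame (ketone reduction, acylation, desilylation) is shorter than the one chosen here, and on this point the alternative is clearly stronger.
- Against it:
  - The key step creates no stereocentre, so C1, C4, C5 and C9 must all be set beforehand on a cyclopentane with three contiguous substituted carbons, two of them fully substituted. The hardest part of the target is left to a long linear preparation of A4.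
  - Exo-dig closures of this kind are well behaved for five- and six-membered rings, but a seven-membered closure competes poorly with protodesilylation of the enol ether and hydration of the alkyne.
  - The β-silyloxy ketone and the contra-steric reduction at C6 return as in alternative 1.
- Comparison: the chosen route spends its key step on the problem this alternative postpones, forming ring B and the quaternary C1 together from a ten-carbon chiral-pool piece.

**Alternative 3:** C1–C5 and C6–C7 are disconnected, with the C7–C9 bond of a cyclopropane as third partner, giving the acyclic yne–vinylcyclopropane A6.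
- Forward key step: a chlorocarbonylrhodium catalyst (monovalent rhodium) effects the intramolecular (5+2) cycloaddition to the bicyclic diene A5, closing both rings.
- For it: the step is catalytic and atom-economic, closes both rings, and leaves the C9 oxygen in place as a silyl enol ether. On rings per step and on C9 oxygenation it is stronger than the chosen route. It gives the same C5=C6 alkene as 10, so the hydroboration question is identical and the two are equal there.
- Against it:
  - C4 again needs asymmetric synthesis, here as a propargylic tertiary carbinol whose two alkyl groups (isopropyl and a primary chain) are hard to tell apart.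
  - C1 would arise from a trisubstituted alkene whose fully substituted terminus must bond to the alkyne, a substitution pattern that slows metallacycle formation, and its face is governed only by C4 through the tether.
  - A5 lacks C14, which would have to be added at C8 by regioselective α-methylenation after unmasking the C9 ketone, followed by a stereoselective 1,2-reduction.
- Comparison: the chosen route has C14 from the outset, C4 from the pool, and catalyst control over C1.

Key step: step 6

Assumption: 1 is used in high enantiomeric purity (commercial material, enriched beforehand if necessary); its carbinol carbon becomes C4 without any bond to it being broken.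

Daucane numbering (C1–C15, as in the analysis) is used in the names of 10–15 and 20–22.

## Route

Step 1
Reactants: 1 (S)-terpinen-4-ol
Product: 2 triethyl{[(1S)-4-methyl-1-(propan-2-yl)cyclohex-3-en-1-yl]oxy}silane
Conditions: Et3SiOTf, 2,6-lutidine, CH2Cl2, −78 → 0 °C
Reagents that add atoms: triethylsilyl trifluoromethanesulfonate, CC[Si](CC)(CC)OS(=O)(=O)C(F)(F)F
Why: Silylation of a tertiary alcohol with a silyl triflate and a hindered pyridine base is reliable; the ether prevents hemiketal formation after ozonolysis and O–H insertion of the carbenoid in step 6, and the stereocentre is not touched.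

Step 2
Reactants: 2 triethyl{[(1S)-4-methyl-1-(propan-2-yl)cyclohex-3-en-1-yl]oxy}silane
Product: 4 (3S)-6-oxo-3-(propan-2-yl)-3-(triethylsilyloxy)heptanal, via secondary ozonide 3 (not isolated)
Conditions: O3, CH2Cl2, −78 °C; then PPh3, −78 °C → rt
Reagents that add atoms: ozone, [O-][O+]=O
Why: Ozonolysis with reductive work-up cleaves the only C=C bond to the 1,6-keto aldehyde; no bond to the carbinol carbon is involved, so its configuration is kept.

Step 3
Reactants: 4 (3S)-6-oxo-3-(propan-2-yl)-3-(triethylsilyloxy)heptanal
Product: 5 (5R)-2-methyl-5-(propan-2-yl)-5-(triethylsilyloxy)cyclopent-1-ene-1-carbaldehyde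
Conditions: piperidine (0.3 equiv), AcOH (0.3 equiv), toluene, 60 °C
Reagents that add atoms: none
Why: Intramolecular aldol condensation under enamine catalysis: the amine condenses faster with the aldehyde than with the ketone, so the aldehyde α-carbon (future C5) adds to the ketone carbonyl (future C1) in a five-membered (5-enolexo) closure and loss of water gives the tetrasubstituted enal, the established outcome for 6-oxoheptanals. The descriptor changes from S to R only because the CIP priorities change.

Step 4
Reactants: 5 (5R)-2-methyl-5-(propan-2-yl)-5-(triethylsilyloxy)cyclopent-1-ene-1-carbaldehyde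
Product: 6 (5R)-1-ethenyl-2-methyl-5-(propan-2-yl)-5-(triethylsilyloxy)cyclopent-1-ene
Conditions: Ph3PCH3Br, KOtBu, THF, 0 °C → rt
Reagents that add atoms: methyltriphenylphosphonium bromide, C[P+](c1ccccc1)(c1ccccc1)c1ccccc1.[Br-]
Why: Wittig methylenation: the small unstabilised ylide adds to the hindered aldehyde, which has no α-hydrogen, and cycloreversion of the oxaphosphetane gives the terminal C6=C7 alkene and thus the diene for the key step.

Step 5
Reactants: 7 methyl but-3-enoate
Product: 8 methyl 2-diazobut-3-enoate
Conditions: 4-acetamidobenzenesulfonyl azide, DBU, MeCN, 0 °C; extracted into pentane and used cold at once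
Reagents that add atoms: 4-acetamidobenzenesulfonyl azide, CC(=O)Nc1ccc(cc1)S(=O)(=O)N=[N+]=[N-]
Why: Regitz diazo transfer to the dienolate of a β,γ-unsaturated ester, whose α-CH2 is activated by both the ester and the vinyl group; the product is kept cold and used at once because it cyclises slowly to a pyrazole.

Step 6
Reactants: 6 (5R)-1-ethenyl-2-methyl-5-(propan-2-yl)-5-(triethylsilyloxy)cyclopent-1-ene; 8 methyl 2-diazobut-3-enoate
Product: 10 methyl (1R,4R)-4-(triethylsilyloxy)dauca-5,8-dien-14-oate, via divinylcyclopropane 9 (not isolated)
Conditions: Rh2(S-DOSP)4 (dirhodium tetrakis[(S)-N-(4-dodecylbenzenesulfonyl)prolinate], 1 mol %), hexanes, −20 °C → rt, slow addition of 8 (2.5 equiv); then toluene, 90 °C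
Reagents that add atoms: none
Why: The dirhodium catalyst decomposes 8 to a donor/acceptor vinylcarbenoid with loss of N2, which attacks the terminal carbon C7 of the diene and closes the three-membered ring C6–C7–C8 of 9 by [2+1] addition; the closest known reaction type is the dirhodium-tetracarboxylate-catalysed cyclopropanation of 1,3-dienes by vinyldiazoacetates followed by divinylcyclopropane Cope rearrangement, a formal (4+3) cycloaddition. Chemoselectivity comes from the substrate: such carbenoids do not cyclopropanate tetrasubstituted alkenes, so C1=C5 is left alone, and the silyl ether removes the O–H insertion pathway. As is usual for donor/acceptor carbenoids, the vinyl group ends cis to the cyclopentenyl group, which makes 9 a cis-divinylcyclopropane. Ring B then closes by a [3,3]-sigmatropic shift through a boat transition state in which C10 bonds to C1 while the C6–C8 bond breaks, giving the cyclohepta-1,4-diene with C14 already on C8; the strain released pays for the quaternary centre. C1 is the only new stereocentre that remains, and it is controlled by the configuration at C6 of 9, because only the rotamer with C1 folded over the three-membered ring can react and in it C8 and C10 lie on one face of the cyclopentene. The step therefore needs face selection at C6=C7: the diene is expected to hold C7 on the side of the C4 silyloxy group (smaller near the ring than isopropyl) and to be attacked from the flank of the C1 methyl group, which gives (1S,2S)-9, and Rh2(S-DOSP)4 is chosen as the catalyst enantiomer expected to favour the same face, since its R form is known to deliver aryl- and vinylcarbenoids to the opposite face of monosubstituted alkenes. Heating in toluene is included because the C15 methyl group points into the boat and slows the rearrangement.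

Step 7
Reactants: 10 methyl (1R,4R)-4-(triethylsilyloxy)dauca-5,8-dien-14-oate
Product: 12 methyl (1R,4R,5S,6S)-6-hydroxy-4-(triethylsilyloxy)dauc-8-en-14-oate, via C6 alkylborane 11 (not isolated)
Conditions: BH3·THF, THF, 0 °C → rt; then NaBO3·4H2O, THF/H2O, rt
Reagents that add atoms: borane–tetrahydrofuran, [BH3-][O+]1CCCC1 (boron of 11); sodium perborate, [Na+].[Na+].O[B-]1(O)OO[B-](O)(O)OO1 (oxygen on C6)
Why: Hydroboration–oxidation: borane adds syn across the trisubstituted C5=C6 bond with boron on the less substituted C6, from the face opposite the angular C15 methyl and the C4 silyloxy group, so H5 ends anti to C15 (trans ring fusion) and, after oxidation with retention, O6 ends cis to H5. The electron-poor, α-substituted C8=C9 bond of the enoate is expected to react more slowly, and perborate spares the methyl ester.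

Step 8
Reactants: 12 methyl (1R,4R,5S,6S)-6-hydroxy-4-(triethylsilyloxy)dauc-8-en-14-oate
Product: 13 (1R,4R,5S,6S)-4-(triethylsilyloxy)dauc-8-ene-6,14-diol
Conditions: i-Bu2AlH (4 equiv), CH2Cl2, −78 → 0 °C; aq. potassium sodium tartrate
Reagents that add atoms: none
Why: 1,2-Reduction of the α,β-unsaturated ester by an aluminium hydride gives the allylic alcohol needed for directed epoxidation; the free C6 hydroxyl only consumes one equivalent of hydride and the silyl ether is inert.

Step 9
Reactants: 13 (1R,4R,5S,6S)-4-(triethylsilyloxy)dauc-8-ene-6,14-diol
Product: 14 (1R,4R,5S,6S,8S,9S)-8,9-epoxy-4-(triethylsilyloxy)daucane-6,14-diol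
Conditions: Ti(OiPr)4 (20 mol %), L-(+)-diethyl tartrate (24 mol %), t-BuOOH, 4 Å MS, CH2Cl2, −20 °C
Reagents that add atoms: tert-butyl hydroperoxide, CC(C)(C)OO
Why: Sharpless asymmetric epoxidation: the titanium tartrate complex binds the allylic C14 hydroxyl, and L-(+)-tartrate delivers oxygen to the face of C8=C9 that gives the (8S,9S)-epoxide, placing the C9 oxygen on the side of H5 and O6 as in 22. The angular methyl on the other face and the homoallylic C6 hydroxyl on the same face should make the substrate's own preference the matched one, and no other alkene is present.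

Step 10
Reactants: 14 (1R,4R,5S,6S,8S,9S)-8,9-epoxy-4-(triethylsilyloxy)daucane-6,14-diol
Product: 15 (1R,4R,5S,6S,8R,9S)-8,9-epoxy-14-iodo-4-(triethylsilyloxy)daucan-6-ol
Conditions: I2, PPh3, imidazole, CH2Cl2, 0 °C
Reagents that add atoms: iodine, [I][I]
Why: Appel-type iodination converts the primary C14 hydroxyl into the iodide by SN2 displacement of the oxyphosphonium ion; the hindered secondary C6 hydroxyl reacts far more slowly and the epoxide is stable in the buffered medium. The C8 descriptor becomes R only because iodine raises the priority of C14.

Step 11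
Reactants: 16 4-hydroxybenzoic acid
Product: 18 4-(tert-butyldimethylsilyloxy)benzoic acid, via silyl ester 17 (not isolated)
Conditions: t-BuMe2SiCl (2.3 equiv), imidazole, DMF, rt; then AcOH/THF/H2O, rt
Reagents that add atoms: tert-butyldimethylsilyl chloride, CC(C)(C)[Si](C)(C)Cl
Why: Both acidic hydroxyls are silylated, and the silyl ester, far more labile than the aryl silyl ether, is hydrolysed selectively by aqueous acetic acid; the phenol must be masked so that the acid chloride cannot acylate itself.

Step 12
Reactants: 18 4-(tert-butyldimethylsilyloxy)benzoic acid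
Product: 19 4-(tert-butyldimethylsilyloxy)benzoyl chloride
Conditions: (COCl)2, DMF (cat.), CH2Cl2, 0 °C → rt; evaporated and used crude
Reagents that add atoms: oxalyl chloride, O=C(Cl)C(=O)Cl
Why: Standard conversion of a carboxylic acid into its chloride through a chloroiminium (Vilsmeier-type) catalyst; the by-products are volatile and the aryl silyl ether survives the brief exposure to HCl.

Step 13
Reactants: 15 (1R,4R,5S,6S,8R,9S)-8,9-epoxy-14-iodo-4-(triethylsilyloxy)daucan-6-ol; 19 4-(tert-butyldimethylsilyloxy)benzoyl chloride
Product: 20 (1R,4R,5S,6S,8R,9S)-8,9-epoxy-14-iodo-4-(triethylsilyloxy)daucan-6-yl 4-(tert-butyldimethylsilyloxy)benzoate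
Conditions: DMAP, Et3N, CH2Cl2, 0 → 35 °C
Reagents that add atoms: none
Why: Nucleophile-catalysed acylation through the acylpyridinium ion: the C6 hydroxyl is the only free one, since O4 is silylated and O9 is held in the epoxide, so no selectivity among hydroxyls is needed. The neopentyl-type C14 and the fully substituted C8 slow SN2 attack on the iodide and the epoxide.

Step 14
Reactants: 20 (1R,4R,5S,6S,8R,9S)-8,9-epoxy-14-iodo-4-(triethylsilyloxy)daucan-6-yl 4-(tert-butyldimethylsilyloxy)benzoate
Product: 21 (1R,4R,5S,6S,9S)-9-hydroxy-4-(triethylsilyloxy)dauc-8(14)-en-6-yl 4-(tert-butyldimethylsilyloxy)benzoate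
Conditions: Zn dust (activated), NH4Cl, EtOH, 60 °C
Reagents that add atoms: none
Why: Reductive opening of a 2,3-epoxy iodide: zinc inserts into the C14–I bond and the organozinc undergoes β-elimination with cleavage of the C8–O bond, giving the exocyclic C8=C14 alkene and the C9 alkoxide. The C9–O bond is not broken, so the configuration from step 9 is retained, and esters and silyl ethers are inert to zinc in ethanol.

Step 15
Reactants: 21 (1R,4R,5S,6S,9S)-9-hydroxy-4-(triethylsilyloxy)dauc-8(14)-en-6-yl 4-(tert-butyldimethylsilyloxy)benzoate
Product: 22 ferugin, (1R,4R,5S,6S,9S)-4,9-dihydroxydauc-8(14)-en-6-yl 4-hydroxybenzoate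
Conditions: Bu4NF, AcOH, THF, 0 °C → rt
Reagents that add atoms: none
Why: Fluoride-mediated desilylation cleaves the aryl silyl ether quickly and the tertiary triethylsilyl ether more slowly; acetic acid buffers the alkoxide and phenoxide that would otherwise promote migration of the aroyl group to O9, and no stereocentre is involved.

## Compound list

1 | (S)-terpinen-4-ol, (1S)-4-methyl-1-(propan-2-yl)cyclohex-3-en-1-ol | CC1=CC[C@](O)(C(C)C)CC1 | starting material
2 | triethyl{[(1S)-4-methyl-1-(propan-2-yl)cyclohex-3-en-1-yl]oxy}silane | CC1=CC[C@](O[Si](CC)(CC)CC)(C(C)C)CC1 | intermediate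
3 | secondary ozonide of 2 (1,2,4-trioxolane across the former ring alkene; both bridged diastereomers) | CC12CC[C@@](O[Si](CC)(CC)CC)(C(C)C)CC(OO1)O2 | intermediate (not isolated)
4 | (3S)-6-oxo-3-(propan-2-yl)-3-(triethylsilyloxy)heptanal | CC(=O)CC[C@@](O[Si](CC)(CC)CC)(C(C)C)CC=O | intermediate
5 | (5R)-2-methyl-5-(propan-2-yl)-5-(triethylsilyloxy)cyclopent-1-ene-1-carbaldehyde | O=CC1=C(C)CC[C@@]1(O[Si](CC)(CC)CC)C(C)C | intermediate
6 | (5R)-1-ethenyl-2-methyl-5-(propan-2-yl)-5-(triethylsilyloxy)cyclopent-1-ene | C=CC1=C(C)CC[C@@]1(O[Si](CC)(CC)CC)C(C)C | intermediate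
7 | methyl but-3-enoate | C=CCC(=O)OC | starting material
8 | methyl 2-diazobut-3-enoate | C=CC(=[N+]=[N-])C(=O)OC | intermediate
9 | methyl (1S,2S)-1-ethenyl-2-[(5R)-2-methyl-5-(propan-2-yl)-5-(triethylsilyloxy)cyclopent-1-en-1-yl]cyclopropane-1-carboxylate (vinyl cis to cyclopentenyl) | COC(=O)[C@]1(C=C)C[C@H]1C1=C(C)CC[C@@]1(O[Si](CC)(CC)CC)C(C)C | intermediate (not isolated)
10 | methyl (1R,4R)-4-(triethylsilyloxy)dauca-5,8-dien-14-oate (bicyclo[5.3.0]deca-5,8-diene, ester on C8, methyl on C1) | COC(=O)C=1CC=C2[C@](C)(CC[C@@]2(O[Si](CC)(CC)CC)C(C)C)CC=1 | intermediate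
11 | C6 alkylborane of 10 (BH2 on C6, H on C5, both anti to the C15 methyl) | COC(=O)C=1C[C@H](B)[C@@H]2[C@](C)(CC[C@@]2(O[Si](CC)(CC)CC)C(C)C)CC=1 | intermediate (not isolated)
12 | methyl (1R,4R,5S,6S)-6-hydroxy-4-(triethylsilyloxy)dauc-8-en-14-oate | COC(=O)C=1C[C@H](O)[C@@H]2[C@](C)(CC[C@@]2(O[Si](CC)(CC)CC)C(C)C)CC=1 | intermediate
13 | (1R,4R,5S,6S)-4-(triethylsilyloxy)dauc-8-ene-6,14-diol | OCC=1C[C@H](O)[C@@H]2[C@](C)(CC[C@@]2(O[Si](CC)(CC)CC)C(C)C)CC=1 | intermediate
14 | (1R,4R,5S,6S,8S,9S)-8,9-epoxy-4-(triethylsilyloxy)daucane-6,14-diol | OC[C@@]12C[C@H](O)[C@@H]3[C@](C)(CC[C@@]3(O[Si](CC)(CC)CC)C(C)C)C[C@@H]1O2 | intermediate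
15 | (1R,4R,5S,6S,8R,9S)-8,9-epoxy-14-iodo-4-(triethylsilyloxy)daucan-6-ol | IC[C@@]12C[C@H](O)[C@@H]3[C@](C)(CC[C@@]3(O[Si](CC)(CC)CC)C(C)C)C[C@@H]1O2 | intermediate
16 | 4-hydroxybenzoic acid | O=C(O)c1ccc(O)cc1 | starting material
17 | tert-butyldimethylsilyl 4-(tert-butyldimethylsilyloxy)benzoate | CC(C)(C)[Si](C)(C)OC(=O)c1ccc(O[Si](C)(C)C(C)(C)C)cc1 | intermediate (not isolated)
18 | 4-(tert-butyldimethylsilyloxy)benzoic acid | O=C(O)c1ccc(O[Si](C)(C)C(C)(C)C)cc1 | intermediate
19 | 4-(tert-butyldimethylsilyloxy)benzoyl chloride | O=C(Cl)c1ccc(O[Si](C)(C)C(C)(C)C)cc1 | intermediate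
20 | (1R,4R,5S,6S,8R,9S)-8,9-epoxy-14-iodo-4-(triethylsilyloxy)daucan-6-yl 4-(tert-butyldimethylsilyloxy)benzoate | IC[C@@]12C[C@H](OC(=O)c4ccc(O[Si](C)(C)C(C)(C)C)cc4)[C@@H]3[C@](C)(CC[C@@]3(O[Si](CC)(CC)CC)C(C)C)C[C@@H]1O2 | intermediate
21 | (1R,4R,5S,6S,9S)-9-hydroxy-4-(triethylsilyloxy)dauc-8(14)-en-6-yl 4-(tert-butyldimethylsilyloxy)benzoate | C=C1C[C@H](OC(=O)c2ccc(O[Si](C)(C)C(C)(C)C)cc2)[C@@H]2[C@](C)(CC[C@@]2(O[Si](CC)(CC)CC)C(C)C)C[C@@H]1O | intermediate
22 | ferugin, (1R,4R,5S,6S,9S)-4,9-dihydroxydauc-8(14)-en-6-yl 4-hydroxybenzoate | C=C1C[C@H](OC(=O)c2ccc(O)cc2)[C@@H]2[C@](C)(CC[C@@]2(O)C(C)C)C[C@@H]1O | target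

## Step count and least certain steps

Total step count: 15. Longest linear sequence: 12 steps from 1 (steps 1–4, 6–10, 13–15); steps 5, 11 and 12 prepare 8 and 19.

**Step 6 (key step).** The most likely failure is insufficient face selection at C6=C7, because the bias of the C4 centre and that of the catalyst may not reinforce each other; this would give the C1 epimer of 10. Next in likelihood is loss of 8 by electrocyclisation to a pyrazole or by reaction at its vinyl terminus before it meets the hindered diene. The fallback sets out from 6 and returns at 10. Commercial methyl acetoacetate would be converted by diazo transfer into methyl 2-diazo-3-oxobutanoate F1 and O-silylated (t-BuMe2SiOTf, Et3N) to methyl 3-(tert-butyldimethylsilyloxy)-2-diazobut-3-enoate F2. This vinyldiazoacetate can be stored, reacts cleanly at the carbenoid carbon, and is the best-precedented partner for enantioselective reactions of this type with Rh2(S-PTAD)4 (dirhodium tetrakis[(S)-(1-adamantyl)(phthalimido)acetate]). With 6 it would pass through the silyloxy divinylcyclopropane F3 to the 9-silyloxy diene ester F4. Selective cleavage of the enol silyl ether (Bu4NF, AcOH, THF, −40 °C) would give the β-keto ester F5, which would be converted into the enol triflate F6 (NaH, PhNTf2) and reduced (Pd(OAc)2, PPh3, HCO2H, Et3N, DMF) to 10.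

**Step 7.** The most likely failure is competing reaction of borane with the conjugated ester, either reduction or delivery of a second B–H from the C6 borane across ring B to C8=C9, because the hindered C5=C6 bond reacts slowly. Attack on the methyl-bearing face is the lesser concern. The fallback sets out from 10 and returns at 15, with the order of events changed so that no enoate is present when borane is used. Reduction of 10 (i-Bu2AlH) would give the dienol F7. Sharpless epoxidation with the same tartrate, which leaves the undirected C5=C6 bond alone, would give the epoxy alcohol F8, and iodination (I2, PPh3, imidazole) the epoxy iodide F9. Hydroboration of the only remaining alkene through the C6 alkylborane F10 and perborate oxidation would then give 15.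

**Step 13.** The most likely failure is slow acylation of the hindered C6 hydroxyl, during which chloride or the nucleophilic catalyst opens the epoxide or displaces iodide. The fallback sets out from 15 and returns at 22. Zinc opening of 15 would give the 6,9-diol F11, and the less hindered allylic C9 hydroxyl would be silylated selectively (t-BuMe2SiCl, imidazole) to the 9-silyl ether F12. The C6 hydroxyl of this robust compound would be acylated with 19 under forcing conditions (DMAP, Et3N, 1,2-dichloroethane, 60 °C) to the tris-silylated ester F13, and global desilylation (Bu4NF, AcOH) would give 22.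

**Step 15.** The most likely failure is migration of the aroyl group from O6 to the cofacial O9, or incomplete cleavage of the hindered tertiary silyl ether, under fluoride. The fallback sets out from 20 and returns at 22. 20 would be desilylated first (Bu4NF, AcOH), while O9 is still part of the epoxide and cannot accept the acyl group, to give the epoxy iodide with free phenol and free C4 hydroxyl F14. The neutral zinc opening (Zn, NH4Cl, EtOH) would then give 22 directly.

## Further compounds

F1 | step 6 | methyl 2-diazo-3-oxobutanoate | CC(=O)C(=[N+]=[N-])C(=O)OC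
F2 | step 6 | methyl 3-(tert-butyldimethylsilyloxy)-2-diazobut-3-enoate | C=C(O[Si](C)(C)C(C)(C)C)C(=[N+]=[N-])C(=O)OC
F3 | step 6 | methyl (1R,2S)-1-[1-(tert-butyldimethylsilyloxy)ethenyl]-2-[(5R)-2-methyl-5-(propan-2-yl)-5-(triethylsilyloxy)cyclopent-1-en-1-yl]cyclopropane-1-carboxylate | COC(=O)[C@]1(C(=C)O[Si](C)(C)C(C)(C)C)C[C@H]1C1=C(C)CC[C@@]1(O[Si](CC)(CC)CC)C(C)C
F4 | step 6 | methyl (1R,4R)-9-(tert-butyldimethylsilyloxy)-4-(triethylsilyloxy)dauca-5,8-dien-14-oate | COC(=O)C=1CC=C2[C@](C)(CC[C@@]2(O[Si](CC)(CC)CC)C(C)C)CC=1O[Si](C)(C)C(C)(C)C
F5 | step 6 | methyl (1R,4R)-9-oxo-4-(triethylsilyloxy)dauc-5-en-14-oate (C8 epimers and enol form) | COC(=O)C1CC=C2[C@](C)(CC[C@@]2(O[Si](CC)(CC)CC)C(C)C)CC1=O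
F6 | step 6 | methyl (1R,4R)-4-(triethylsilyloxy)-9-(trifluoromethanesulfonyloxy)dauca-5,8-dien-14-oate | COC(=O)C=1CC=C2[C@](C)(CC[C@@]2(O[Si](CC)(CC)CC)C(C)C)CC=1OS(=O)(=O)C(F)(F)F
F7 | step 7 | (1R,4R)-4-(triethylsilyloxy)dauca-5,8-dien-14-ol | OCC=1CC=C2[C@](C)(CC[C@@]2(O[Si](CC)(CC)CC)C(C)C)CC=1
F8 | step 7 | (1R,4R,8S,9S)-8,9-epoxy-4-(triethylsilyloxy)dauc-5-en-14-ol | OC[C@@]12CC=C3[C@](C)(CC[C@@]3(O[Si](CC)(CC)CC)C(C)C)C[C@@H]1O2
F9 | step 7 | (1R,4R,8R,9S)-8,9-epoxy-14-iodo-4-(triethylsilyloxy)dauc-5-ene | IC[C@@]12CC=C3[C@](C)(CC[C@@]3(O[Si](CC)(CC)CC)C(C)C)C[C@@H]1O2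
F10 | step 7 | C6 alkylborane of F9 (BH2 on C6, H on C5, both anti to the C15 methyl) | IC[C@@]12C[C@H](B)[C@@H]3[C@](C)(CC[C@@]3(O[Si](CC)(CC)CC)C(C)C)C[C@@H]1O2
F11 | step 13 | (1R,4R,5S,6S,9S)-4-(triethylsilyloxy)dauc-8(14)-ene-6,9-diol | C=C1C[C@H](O)[C@@H]2[C@](C)(CC[C@@]2(O[Si](CC)(CC)CC)C(C)C)C[C@@H]1O
F12 | step 13 | (1R,4R,5S,6S,9S)-9-(tert-butyldimethylsilyloxy)-4-(triethylsilyloxy)dauc-8(14)-en-6-ol | C=C1C[C@H](O)[C@@H]2[C@](C)(CC[C@@]2(O[Si](CC)(CC)CC)C(C)C)C[C@@H]1O[Si](C)(C)C(C)(C)C
F13 | step 13 | (1R,4R,5S,6S,9S)-9-(tert-butyldimethylsilyloxy)-4-(triethylsilyloxy)dauc-8(14)-en-6-yl 4-(tert-butyldimethylsilyloxy)benzoate | C=C1C[C@H](OC(=O)c2ccc(O[Si](C)(C)C(C)(C)C)cc2)[C@@H]2[C@](C)(CC[C@@]2(O[Si](CC)(CC)CC)C(C)C)C[C@@H]1O[Si](C)(C)C(C)(C)C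
F14 | step 15 | (1R,4R,5S,6S,8R,9S)-8,9-epoxy-4-hydroxy-14-iododaucan-6-yl 4-hydroxybenzoate | IC[C@@]12C[C@H](OC(=O)c4ccc(O)cc4)[C@@H]3[C@](C)(CC[C@@]3(O)C(C)C)C[C@@H]1O2
A1 | alternative 1 | trans-fused bicyclo[5.3.0]dec-9-en-6-one with 9-trimethylsilyloxy and 4-triethylsilyloxy groups | C1CC(=O)[C@@H]2[C@](C)(CC[C@@]2(O[Si](CC)(CC)CC)C(C)C)C=C1O[Si](C)(C)C
A2 | alternative 1 | acyclic chloromethyl ketone with a tethered 2-(trimethylsilyloxy)diene and the C4 triethylsilyloxy carbinol | ClCC(=O)C[C@](O[Si](CC)(CC)CC)(C(C)C)CC/C(C)=C/C(=C)O[Si](C)(C)C
A3 | alternative 2 | daucan-6-one with C8 methylene, 4-triethylsilyloxy and 9-(tert-butyldimethylsilyloxy) groups | C=C1CC(=O)[C@@H]2[C@](C)(CC[C@@]2(O[Si](CC)(CC)CC)C(C)C)C[C@@H]1O[Si](C)(C)C(C)(C)C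
A4 | alternative 2 | cyclopentane bearing the C6=C7 silyl enol ether on C5 and the silyloxy propargyl arm on C1 | C=C(O[Si](C)(C)C(C)(C)C)[C@@H]1[C@](C)(CC[C@@]1(O[Si](CC)(CC)CC)C(C)C)C[C@H](O[Si](C)(C)C(C)(C)C)C#C
A5 | alternative 3 | bicyclo[5.3.0]deca-5,9-diene with 9-(tert-butyldimethylsilyloxy) and 4-triethylsilyloxy groups | C1CC=C2[C@](C)(CC[C@@]2(O[Si](CC)(CC)CC)C(C)C)C=C1O[Si](C)(C)C(C)(C)C
A6 | alternative 3 | acyclic yne–vinylcyclopropane with the C4 triethylsilyloxy carbinol and a 1-silyloxycyclopropyl group | C#C[C@](O[Si](CC)(CC)CC)(C(C)C)CC/C(C)=C/C1(O[Si](C)(C)C(C)(C)C)CC1
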